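**Remark:** ring A is the acylphloroglucinol ring (primed locants, C1' bearing the cinnamoyl group), ring B the phenyl of the styryl unit, ring C the 2-hydroxybenzyl ring. Ketone 1, benzaldehyde 3 and 2-hydroxybenzyl alcohol 7 are assumed to be purchasable.

## The problem

Target 9 is a 2'-hydroxychalcone in which three benzene rings are joined only by acyclic links: the C(=O)–CH=CH chain between ring A and ring B, and one methylene between C3' of ring A and the carbon of ring C ortho to its hydroxyl. There is no stereocentre; the only stereochemical element is the E geometry of the enone, which an aldol condensation sets thermodynamically and which then only has to be preserved (light, reversible conjugate addition). The real difficulty is the substitution pattern of ring A, a pentasubstituted acylphloroglucinol with C1' cinnamoyl, C2' OH, C3' CH2Ar, C4' OH, C5' H and C6' OMe. The benzyl group must go to C3' and not to the similarly electron-rich C5', once and not twice, and only the 6'-oxygen may be methylated. Several groups forbid rough treatment: the 2'-hydroxyl can add to the enone β-carbon and close a flavanone under acid, base or long heating; the enone rules out hydrogenation, hydride reagents and hard nucleophiles; ring A with two free hydroxyls over-alkylates and oxidises easily. The enabling feature is the C3'–CH2–C(aryl) unit whose aryl carbon next to the bridge carries an OH. A methylene ortho to a phenol is the retron of an ortho-quinone methide, and C3', flanked by the chelated 2'-OH and the 4'-OH, is the enolic carbon of a phloroglucinol, the kind of nucleophile such an electrophile accepts. Cutting that one bond leaves cardamonin 6, in which oxygen pattern, methyl ether and enone geometry are already settled.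

## Retrosynthesis

**Target 9 ⇒ chalcone 6 + ortho-quinone methide 8 (from alcohol 7).** The bond cut is C3'–CH2. The neighbouring cuts are less attractive: breaking CH2–C(ring C) needs a ring A benzylic nucleophile or radical and a protected aryl halide, and breaking the enone first leaves the benzylation problem untouched on a smaller ketone. The chosen cut removes ring C and the bridge together and leaves 6, which already has the methyl ether, both free hydroxyls and the E-enone, plus 7, a bulk chemical that loses water to give 8. The forward reaction must deliver 8 to C3' and not to C5' or to oxygen, stop after one alkylation, and leave the 2'-hydroxy enone open and E-configured. It is run on unprotected 6 because the free 2'- and 4'-hydroxyls are what make C3' nucleophilic.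

**Chalcone 6 ⇒ methoxymethyl ether 5.** No skeletal bond is cut; the 4'-hydroxyl is masked. Compound 6 can be bought in small amounts, but the key step uses it in excess, so a gram-scale preparation is included. The acetal survives the strongly basic condensation and is removed by dilute acid near room temperature, which should be mild enough not to close the flavanone. A benzyl ether would need hydrogenolysis, which the enone does not tolerate, and a silyl ether would not survive the alkali.

**Chalcone 5 ⇒ ketone 2 + benzaldehyde 3, through aldol adduct 4.** The Cα=Cβ double bond is cut. Attaching a complete cinnamoyl unit to ring A by C-acylation is rejected: electron-rich phenols add to the cinnamoyl double bond and close to chromanone-type products, and the acylation would raise its own site problem. The condensation gives the E-enone under thermodynamic control from two simple components. It requires that the ketone can still be enolised, which is why the 4'-oxygen, whose phenoxide is conjugated with the carbonyl, is capped in 2, leaving only the chelated 2'-phenoxide.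

**Ketone 2 ⇒ ketone 1.** The O–CH2 bond of the acetal is cut. Compound 1 already has the ring A oxygenation of the target with the methyl ether in place, so no methylation selectivity has to be engineered. The forward reaction must alkylate the 4-hydroxyl and spare the 2-hydroxyl, which the hydrogen bond of the latter to the acetyl group should ensure. Compounds 1, 3 and 7 are the purchased materials.

## Roads not taken

**Alternative 1:** Ring A is built, not bought. The cut runs through three ring bonds, C2'–C3', C4'–C5' and C1'–C2'. 3-Methoxycyclobutenone A1 is heated with the benzyl-substituted triisopropylsiloxyalkyne A2 (Danheiser benzannulation). A1 opens to a vinylketene, which adds to A2 in a [2+2] cycloaddition; the new cyclobutenone opens, the dienylketene closes by 6π electrocyclisation and tautomerises to phenol A3, 5-methoxy-2-[2-(methoxymethoxy)benzyl]-3-(triisopropylsilyloxy)phenol.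
- Merits: the connectivity of the two components puts the benzyl group between a free hydroxyl (the future 2'-OH) and a silyl ether (the future 4'-OH), with the methoxy group para to it. A C5' isomer cannot arise, and the three oxygens come out differentiated, so the free hydroxyl could direct the later acylation to C1'.
- Weak points: neither A1 nor A2 is a routine catalogue compound; A2 needs an ynolate homologation of a 3-arylpropanoate and O-silylation and is moisture-sensitive. A3 still lacks the whole cinnamoyl unit, so C-acylation, condensation and two deprotections follow, for roughly ten operations.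
- Comparison: in site control this road is clearly better than the chosen one, which relies on an intrinsic bias of ring A. The chosen plan sets against it four steps in place of about ten, a purchased ring A with complete oxygen pattern, and a last step in which a wrong isomer would show and be separable, backed by a fallback that moves the alkylation to an earlier, more robust stage.

**Alternative 2:** The cut is the CH2–C(ring C) bond, the other side of the bridge. The N-hydroxyphthalimide ester A4 of the ring A acetic acid is reduced at a cathode in the presence of NiCl2·DME and a bipyridine ligand. The benzylic radical from decarboxylative fragmentation is captured by nickel and coupled with the MOM ether of 2-iodophenol A5 to give diarylmethane A6, 5-methoxy-1,3-bis(methoxymethoxy)-2-[2-(methoxymethoxy)benzyl]benzene.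
- Merits: the methylene already sits on ring A between two equivalent acetal oxygens, so symmetry defines C3'. After the acetals of A6 are removed, the two open positions of ring A are again equivalent, so acylation can give only one isomer. The coupling tolerates ethers and acetals.
- Weak points: A4 needs several steps. The radical is flanked by two ortho alkoxy groups and A5 is ortho-substituted, a crowded pairing in which radical dimerisation and simple reduction compete. A6 again lacks the cinnamoyl unit, which would have to come in as an acetyl group followed by condensation, since cinnamoyl electrophiles cyclise onto free phloroglucinols. Electrochemical equipment is required.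
- Comparison: regiochemistry by symmetry is better than regiochemistry by bias, and here the chosen plan is the weaker one. It sets against this less than half the step count, no protecting-group traffic on ring C, and a disconnection that uses the ortho hydroxyl of ring C instead of masking it.

**Alternative 3:** The cut is Cβ–C(ipso) of ring B. The tris-MOM-protected ring A vinyl ketone A7 is coupled with iodobenzene A8 under Pd(OAc)2 catalysis (Heck reaction). Oxidative addition of A8 to zerovalent palladium formed in the flask, syn insertion of the vinyl group and syn β-hydride elimination give the tris-MOM ether A9 of the target chalcone with E geometry.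
- Merits: reliable E selectivity; the bond is made on a substrate with no free 2'-OH, so flavanone closure cannot occur at that stage; ring B could be varied late.
- Weak points: the difficult part is untouched, since A7 already carries the C3' benzyl group and must be made by one of the other disconnections. Doubly ortho-substituted aryl vinyl ketones are polymerisation-prone Michael acceptors. Ring B is a plain phenyl that an aldehyde delivers by condensation with the same E outcome and no palladium. Final removal of three acetals exposes the 2'-hydroxy enone to acid, as in step 3 of the chosen route.
- Comparison: equal in geometry control and somewhat better in shielding the enone while the bond is made; worse in length and in postponing the real problem. The chosen plan makes the enone early by condensation and spends its key step on the bridge bond.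

Key step: step 4

## Route

Step 1
Reactants: 1 1-(2,4-dihydroxy-6-methoxyphenyl)ethanone (2',4'-dihydroxy-6'-methoxyacetophenone)
Product: 2 1-[2-hydroxy-6-methoxy-4-(methoxymethoxy)phenyl]ethanone
Conditions: MOMCl (1.1 equiv), K2CO3 (1.5 equiv), acetone, 0 °C → rt
Reagents that add atoms: chloromethyl methyl ether, COCCl
Why: Williamson-type O-alkylation (MOM ether formation); the 4-hydroxyl, para to the acetyl group and not hydrogen-bonded, is the more acidic and accessible phenol, whereas the 2-hydroxyl is held in a six-membered chelate with the carbonyl and should stay free with one equivalent of reagent and a mild base.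

Step 2
Reactants: 2 1-[2-hydroxy-6-methoxy-4-(methoxymethoxy)phenyl]ethanone; 3 benzaldehyde
Product: 5 (E)-1-[2-hydroxy-6-methoxy-4-(methoxymethoxy)phenyl]-3-phenylprop-2-en-1-one, via aldol adduct 4 (not isolated)
Conditions: KOH (50% aq), EtOH, 0 °C → rt; then cold 1 M HCl to pH 5
Reagents that add atoms: none
Why: Claisen–Schmidt condensation; the ketone enolate adds to the non-enolisable aldehyde and E1cB loss of hydroxide from 4 gives the conjugated enone, whose E geometry is the thermodynamic one; with the 4'-oxygen capped only the chelated 2'-phenoxide is present, so enolisation is not shut down, and the acetal is inert to alkali.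

Step 3
Reactants: 5 (E)-1-[2-hydroxy-6-methoxy-4-(methoxymethoxy)phenyl]-3-phenylprop-2-en-1-one
Product: 6 cardamonin, (E)-1-(2,4-dihydroxy-6-methoxyphenyl)-3-phenylprop-2-en-1-one
Conditions: 3 M aq HCl, MeOH, rt → 40 °C, dark
Reagents that add atoms: none
Why: Acid-catalysed acetal solvolysis; the aryl MOM ether ionises to an oxocarbenium ion that methanol traps, under conditions mild enough that the 2'-hydroxy enone should neither close to the flavanone nor lose its E geometry.

Step 4
Reactants: 6 cardamonin, (E)-1-(2,4-dihydroxy-6-methoxyphenyl)-3-phenylprop-2-en-1-one; 7 2-hydroxybenzyl alcohol
Product: 9 (E)-1-[2,4-dihydroxy-3-(2-hydroxybenzyl)-6-methoxyphenyl]-3-phenylprop-2-en-1-one, via ortho-quinone methide 8 (not isolated)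
Conditions: anhydrous ZnCl2 (1.5 equiv), 1,4-dioxane, 85 °C, N2, dark; 7 (0.7 equiv) added slowly
Reagents that add atoms: none
Why: ZnCl2 binds the benzylic hydroxyl of 7 and, with loss of water, releases ortho-quinone methide 8 (free or zinc-bound), whose exocyclic CH2 is a soft carbon electrophile. C3' of 6 adds to it in a Friedel–Crafts-type conjugate addition and the resulting cyclohexadienone tautomerises at once, so that ring A and ring C are both aromatic again; this makes the C–C bond irreversible, whereas an aryl benzyl ether from O-attack can ionise back to 8 under the same conditions. The closest known reaction type is the ZnCl2-mediated C-benzylation of acylphloroglucinol-type dihydrochalcones and flavanones with 2-hydroxybenzyl alcohols. No ring is closed and no stereocentre is formed; the E-enone is a spectator, since an electron-poor alkene is a poor partner for the electron-poor heterodiene 8, and protic acid and light are excluded. The step needs site selectivity for C3' over C5': the chelate of the 2'-OH with the carbonyl fixes the C1'=C2' bond, so the free 4'-OH is the enol of the C3'=C4' bond and C3' its nucleophilic carbon, while C5' is the β-carbon of the less reactive C5'=C6' methyl enol ether. In addition C3' is ortho to two oxygens (2'-O and 4'-O) that can deliver 8 through zinc or a hydrogen bond, C5' to only one, and the methyl of the 6'-OMe, turned away from the cinnamoyl group, shields C5'. Mono-alkylation is sought by keeping 6 in excess and adding 7 slowly, so that 8 meets 6 sooner than product 9 or a second molecule of 7; unreacted 6 should be recoverable and any C5' isomer is to be removed by chromatography.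

## Compound list

1 | 1-(2,4-dihydroxy-6-methoxyphenyl)ethanone (2',4'-dihydroxy-6'-methoxyacetophenone) | COc1cc(O)cc(O)c1C(C)=O | starting material
2 | 1-[2-hydroxy-6-methoxy-4-(methoxymethoxy)phenyl]ethanone | COCOc1cc(O)c(C(C)=O)c(OC)c1 | intermediate
3 | benzaldehyde | O=Cc1ccccc1 | starting material
4 | 3-hydroxy-1-[2-hydroxy-6-methoxy-4-(methoxymethoxy)phenyl]-3-phenylpropan-1-one (racemic aldol adduct, not isolated) | COCOc1cc(O)c(C(=O)CC(O)c2ccccc2)c(OC)c1 | intermediate
5 | (E)-1-[2-hydroxy-6-methoxy-4-(methoxymethoxy)phenyl]-3-phenylprop-2-en-1-one | COCOc1cc(O)c(C(=O)/C=C/c2ccccc2)c(OC)c1 | intermediate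
6 | cardamonin, (E)-1-(2,4-dihydroxy-6-methoxyphenyl)-3-phenylprop-2-en-1-one | COc1cc(O)cc(O)c1C(=O)/C=C/c1ccccc1 | intermediate
7 | 2-hydroxybenzyl alcohol | OCc1ccccc1O | starting material
8 | ortho-quinone methide, 6-methylidenecyclohexa-2,4-dien-1-one (not isolated) | C=C1C=CC=CC1=O | intermediate
9 | (E)-1-[2,4-dihydroxy-3-(2-hydroxybenzyl)-6-methoxyphenyl]-3-phenylprop-2-en-1-one | COc1cc(O)c(Cc2ccccc2O)c(O)c1C(=O)/C=C/c1ccccc1 | target

## Step count and risks

Total steps: 4. Longest linear sequence: 4 steps (1 → 2 → 5 → 6 → 9).

**Step 4 (key step).** What may go wrong: attack of 8 at C5' in competition with C3', a second benzylation of the product at C5', self-condensation of 8 with 7, and oxa-Michael closure of the 2'-hydroxyl onto the enone under Lewis acid and heat, in 6 or in 9. Fallback (benzylation before the enone exists): starting from ketone 1, the same alkylation with 7 (ZnCl2, dioxane, now at reflux since no enone is present) should give 1-[2,4-dihydroxy-3-(2-hydroxybenzyl)-6-methoxyphenyl]ethanone F1, from which the C5 isomer and any bis-adduct can be removed on a robust, inexpensive ketone. MOMCl/K2CO3 then caps the 4-hydroxyl and the ring C hydroxyl to give 1-[2-hydroxy-6-methoxy-4-(methoxymethoxy)-3-[2-(methoxymethoxy)benzyl]phenyl]ethanone F2. Claisen–Schmidt condensation with 3 (KOH, EtOH) passes through the aldol adduct 3-hydroxy-1-[2-hydroxy-6-methoxy-4-(methoxymethoxy)-3-[2-(methoxymethoxy)benzyl]phenyl]-3-phenylpropan-1-one F3 (not isolated) to (E)-1-[2-hydroxy-6-methoxy-4-(methoxymethoxy)-3-[2-(methoxymethoxy)benzyl]phenyl]-3-phenylprop-2-en-1-one F4. HCl/MeOH as in step 3 removes both acetals and the route is rejoined at 9.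

**Step 3.** What may go wrong: acid-catalysed oxa-Michael closure of the freed 2'-hydroxy enone to the flavanone, and partial E/Z isomerisation, while the acetal is being cleaved. Fallback (no protecting group, hence no acidic deprotection): from ketone 1, direct Claisen–Schmidt condensation with 3 in concentrated aqueous-ethanolic KOH, the ketone reacting as its bis-phenoxide through the aldol adduct 3-hydroxy-1-(2,4-dihydroxy-6-methoxyphenyl)-3-phenylpropan-1-one F5 (not isolated). This should be slower than step 2 because the 4-phenoxide damps enolisation, but cold neutralisation gives 6 directly, where the route is rejoined.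

**Step 2.** What may go wrong: sluggish enolisation of the doubly ortho-substituted, phenoxide-bearing ketone, so that Cannizzaro disproportionation of 3 takes over, and conjugate addition of the 2'-phenol to the new enone during acidification. Fallback (both phenols capped, no phenoxide present): from 2, NaH/MOMCl in DMF alkylates the chelated hydroxyl to give 1-[2-methoxy-4,6-bis(methoxymethoxy)phenyl]ethanone F6. Condensation with 3 (KOH, EtOH) via the aldol adduct 3-hydroxy-1-[2-methoxy-4,6-bis(methoxymethoxy)phenyl]-3-phenylpropan-1-one F7 (not isolated) gives (E)-1-[2-methoxy-4,6-bis(methoxymethoxy)phenyl]-3-phenylprop-2-en-1-one F8, which cannot cyclise. HCl/MeOH removes both acetals and the route is rejoined at 6.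

## Further compounds

F1 | step 4 | 1-[2,4-dihydroxy-3-(2-hydroxybenzyl)-6-methoxyphenyl]ethanone | COc1cc(O)c(Cc2ccccc2O)c(O)c1C(C)=O
F2 | step 4 | 1-[2-hydroxy-6-methoxy-4-(methoxymethoxy)-3-[2-(methoxymethoxy)benzyl]phenyl]ethanone | COCOc1ccccc1Cc1c(OCOC)cc(OC)c(C(C)=O)c1O
F3 | step 4 | 3-hydroxy-1-[2-hydroxy-6-methoxy-4-(methoxymethoxy)-3-[2-(methoxymethoxy)benzyl]phenyl]-3-phenylpropan-1-one (racemic, not isolated) | COCOc1ccccc1Cc1c(OCOC)cc(OC)c(C(=O)CC(O)c2ccccc2)c1O
F4 | step 4 | (E)-1-[2-hydroxy-6-methoxy-4-(methoxymethoxy)-3-[2-(methoxymethoxy)benzyl]phenyl]-3-phenylprop-2-en-1-one | COCOc1ccccc1Cc1c(OCOC)cc(OC)c(C(=O)/C=C/c2ccccc2)c1O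
F5 | step 3 | 3-hydroxy-1-(2,4-dihydroxy-6-methoxyphenyl)-3-phenylpropan-1-one (racemic, not isolated) | COc1cc(O)cc(O)c1C(=O)CC(O)c1ccccc1
F6 | step 2 | 1-[2-methoxy-4,6-bis(methoxymethoxy)phenyl]ethanone | COCOc1cc(OC)c(C(C)=O)c(OCOC)c1
F7 | step 2 | 3-hydroxy-1-[2-methoxy-4,6-bis(methoxymethoxy)phenyl]-3-phenylpropan-1-one (racemic, not isolated) | COCOc1cc(OC)c(C(=O)CC(O)c2ccccc2)c(OCOC)c1
F8 | step 2 | (E)-1-[2-methoxy-4,6-bis(methoxymethoxy)phenyl]-3-phenylprop-2-en-1-one | COCOc1cc(OC)c(C(=O)/C=C/c2ccccc2)c(OCOC)c1
A1 | alternative 1 | 3-methoxycyclobut-2-en-1-one | COC1=CC(=O)C1
A2 | alternative 1 | triisopropyl({3-[2-(methoxymethoxy)phenyl]prop-1-yn-1-yl}oxy)silane | COCOc1ccccc1CC#CO[Si](C(C)C)(C(C)C)C(C)C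
A3 | alternative 1 | 5-methoxy-2-[2-(methoxymethoxy)benzyl]-3-(triisopropylsilyloxy)phenol | COCOc1ccccc1Cc1c(O)cc(OC)cc1O[Si](C(C)C)(C(C)C)C(C)C
A4 | alternative 2 | 1,3-dioxoisoindolin-2-yl [4-methoxy-2,6-bis(methoxymethoxy)phenyl]acetate | COCOc1cc(OC)cc(OCOC)c1CC(=O)ON1C(=O)c2ccccc2C1=O
A5 | alternative 2 | 1-iodo-2-(methoxymethoxy)benzene | COCOc1ccccc1I
A6 | alternative 2 | 5-methoxy-1,3-bis(methoxymethoxy)-2-[2-(methoxymethoxy)benzyl]benzene | COCOc1ccccc1Cc1c(OCOC)cc(OC)cc1OCOC
A7 | alternative 3 | 1-{6-methoxy-2,4-bis(methoxymethoxy)-3-[2-(methoxymethoxy)benzyl]phenyl}prop-2-en-1-one | COc1cc(OCOC)c(Cc2ccccc2OCOC)c(OCOC)c1C(=O)C=C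
A8 | alternative 3 | iodobenzene | Ic1ccccc1
A9 | alternative 3 | (E)-1-{6-methoxy-2,4-bis(methoxymethoxy)-3-[2-(methoxymethoxy)benzyl]phenyl}-3-phenylprop-2-en-1-one | COc1cc(OCOC)c(Cc2ccccc2OCOC)c(OCOC)c1C(=O)/C=C/c1ccccc1
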